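# Synthesis plan for CNP0137585.0 (compound 41)

## The problem

Compound 41 is a linear phlorotannin of the fuhalol type: seven benzene rings joined only by six diaryl ether oxygens and carrying eighteen free phenolic hydroxyls. The rings are lettered A to G from the 2,4,6-trihydroxyphenyl end to the 3,4,5-trihydroxyphenyl end. Rings B, D and F are 1,3,4,5-tetraoxygenated; rings C and E are pentaoxygenated with a single CH. There is no stereocentre and no C–C bond between rings, so the task is one of oxygen regiochemistry and of joining very electron-rich partners through oxygen. Four of the six ether oxygens (A–B on ring A, C–D on ring C, D–E on ring D, E–F on ring E) sit on a carbon flanked by two oxygen substituents, so one partner of each of these couplings is a hindered, easily oxidised phenol. The free polyphenol, with its pyrogallol- and phloroglucinol-type rings, will not survive base, oxidants or air for long, so every hydroxyl has to be carried masked and released in a last neutral, reductive step. The feature that opens the molecule is ring E: C1 (O to ring D) and C6 (O to ring F) are adjacent and are followed by C5, C4, C3 (three OH) and C2 (H). C1 and C6 are therefore the two β-carbons of an ortho-quinone with carbonyls at C3 and C4, with C5 as an alkoxy-bearing α-carbon. Both ring E ethers can then be made by phenoxide attack on a halogenated ortho-quinone, without a metal.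

## Retrosynthesis

**End game, 41 from 40 from 39.** The last cut removes sixteen O–benzyl bonds and the C2–Br bond of ring E from bromocatechol 40 in one hydrogenolysis. Benzyl is chosen for every hydroxyl because it is the only group that leaves eighteen-fold oxygenated material without acid or base, and the same conditions erase the bromine. Compound 40 is the dithionite reduction product of ortho-quinone 39; this is kept as a separate step so that a stable, purifiable catechol enters the global deprotection.

**Ring E, 39 from 37, 23 and 32.** The two C–O bonds of ring E (C1–O to ring D and C6–O to ring F) are cut together. This divides the heptamer 4 + 1 + 2 and places the two most awkward ether bonds in a step that needs no metal: the D oxygen, which lies between two benzyloxy groups, and the flanked C6 of ring E. The precursors are tribromo-ortho-quinone 37, tetramer phenol 23 and dimer phenol 32; monoadduct 38 is passed through without isolation.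

The forward reaction has to deliver site order. In the locants of 37, C5 (next to the brominated C6) must take the phenoxide of 23, and C4 (next to the benzyl enol ether carbon C3) must be left for that of 32. Three features of 37 are chosen to serve this:
- the C3 benzyloxy group is both the future hydroxyl and the electronic bias between the two β-carbons;
- the α-bromine at C6 activates C5, blocks the only other ring position and keeps the quinone from dimerising;
- the unhindered phenol 32 is reserved for the more crowded, less electrophilic C4.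

**Quinone 37 from 36, 35, 34 and 33.** The quinone is traced to tribromocatechol 36 by a two-electron oxidation and to 3-(benzyloxy)catechol 35 by exhaustive bromination. Compound 35 comes by Dakin oxidation from 34, the regioselective mono-benzyl ether of commercial 2,3-dihydroxybenzaldehyde 33. This avoids the unselective mono-benzylation of pyrogallol.

**Tetramer 23 by three identical cycles.** Each of the three ethers of 23 is cut on the side of the later ring, so that the hindered oxygen always belongs to the phenol and the electrophilic carbon is always unhindered.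
- 23 is the Baeyer–Villiger product of aldehyde 21, which is phenol 18 plus bromoaldehyde 20.
- 18 comes in the same way from aldehyde 16, which is phenol 11 plus bromoaldehyde 15.
- 11 comes from aldehyde 9, which is phenol 5 plus bromoaldehyde 8.

In each block the formyl group marks the carbon that will carry the next oxygen. It activates or at least tolerates the copper-catalysed coupling, and is then converted into the next phenol. The opposite polarity would require 2,6-dialkoxyaryl halides as electrophiles, the worst substrates for any aryl ether coupling. Each ring costs two operations and no protecting-group change.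

**The four blocks for 23.**
- Ring A phenol 5 comes from phloroglucinol 1 by benzylation to 2, formylation to 3 and Baeyer–Villiger oxidation.
- Ring B block 8 comes from commercial 5-bromo-2-hydroxy-3-methoxybenzaldehyde 6 by demethylation to 7 and benzylation.
- Ring C block 15 needs bromine ortho to the formyl group and para to an oxygen. Bromination of a 2,3,4-trioxybenzaldehyde gives the wrong isomer, so the aldehyde is introduced last: formylation of 5-bromo-1,2,3-trimethoxybenzene 12 to 13, then exchange of methyl for benzyl through 14.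
- Ring D block 20 comes in one step from 4-bromo-2,6-difluorobenzaldehyde 19 and benzyl alcohol.

**Dimer 32 from 30, 27 and 29.** The F–G ether is cut on the ring F side. Phenol 27 is made from 3,4,5-trihydroxybenzaldehyde 24 via 25. Bromoaldehyde 29 is made from 3-bromo-4,5-dihydroxybenzaldehyde 28. Coupling gives aldehyde 30, whose Baeyer–Villiger oxidation puts the free hydroxyl of 32 on the ring F carbon that will bond to ring E.

## Roads not taken

**Alternative 1: ring A by Claisen folding of a triketide.**
- Cut: the ring A C–C bond between a CH carbon and the hydroxyl carbon para to the ether.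
- Forward step: the polyanion of methyl 4-aryloxy-3,5-dioxohexanoate A1 closes onto its own ester and enolises to the free A–B triol A2.
- Merit: the ring A ether oxygen is attached to an sp3 carbon before ring A exists, so no coupling to a 2,6-disubstituted, oxidisable phenol is needed. In this respect it is better than step 6 of the chosen route.
- Weak points: it solves one ether of six. A1 is a sensitive α-aryloxy tricarbonyl chain that needs several steps. A2 is a free phloroglucinol whose benzylation competes with C-alkylation, and the allyl group must then be exchanged before ring C can be attached. Rings C to G, including ring E, are left to other chemistry.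
- Comparison: the chosen plan sets against it a ligand system established for hindered phenols in step 6, two operations per ring, and a key step that deals with the hardest ring.

**Alternative 2: ring D by double Claisen annulation.**
- Cut: the two ring D bonds between each hydroxyl carbon and its neighbouring CH carbon.
- Forward step: under alkoxide, the dienolate of glutaconate A3 (rings A to C) is acylated twice by malonate A4 (rings E to G) and aromatises to diester A5.
- Merit: this is the most convergent plan (3 + 1 + 3). It forms two C–C bonds in the fragment union and creates the two hydroxyls that flank the D–E oxygen. Its longest linear sequence would probably be shorter than the twelve steps of the chosen route.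
- Weak points: A5 carries two methoxycarbonyl groups that the target lacks, so two hindered esters must be hydrolysed and decarboxylated on a heavily benzylated heptamer. A4 already contains ring E with its flanked ether, so the hardest ring still has to be built by another method. The β-aryloxy group of A3 is a leaving group toward the alkoxide base.
- Comparison: the chosen plan is nearly as convergent (4 + 1 + 2). Its union product needs only reduction and hydrogenolysis, and it makes both ring E ethers in the union itself.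

**Alternative 3: ring B by Danheiser benzannulation.**
- Cut: two ring B C–C bonds.
- Forward step: heating cyclobutenone A6 with aryl ethynyl ether A7 gives, through vinylketene, [2+2] adduct, ring opening and 6π closure, the A–B phenol A8, which is the same compound as 11.
- Merit: the hindered A–O–B ether is made with no aryl–oxygen coupling, the regiochemistry is set by the annulation, and everything after 11 would be unchanged. For this one bond it is the better road.
- Weak points: both partners are uncommon. A7 is the alkynyl ether of a 2,6-disubstituted phenol and needs strongly basic steps next to benzyl ethers. A6 is a doubly oxygenated cyclobutenone several steps from commercial material. Together they cost more operations than the four (two for 8, coupling, oxidation) that lead from 5 to 11. Only the A–B portion is addressed.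
- Comparison: the chosen plan relies on commercial bromobenzaldehydes and one uniform coupling–oxidation cycle.

Key step: step 25

Assumption: in quinone 37 the β-carbon C5 (neighbour C6 carries bromine) is taken to be more electrophilic than C4 (neighbour C3 carries the benzyloxy donor); if the order were the reverse, adding the two phenols in the opposite sequence would lead to the same product 39.

## Route

Step 1
Reactants: 1 phloroglucinol (benzene-1,3,5-triol)
Product: 2 1,3,5-tris(benzyloxy)benzene
Conditions: BnBr, K2CO3, DMF, 25 °C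
Reagents that add atoms: benzyl bromide, BrCc1ccccc1
Why: Williamson ether synthesis; carbonate in a dipolar aprotic solvent favours O- over C-benzylation of the phloroglucinol anion.

Step 2
Reactants: 2 1,3,5-tris(benzyloxy)benzene
Product: 3 2,4,6-tris(benzyloxy)benzaldehyde
Conditions: POCl3, DMF, 0 → 25 °C; then H2O
Reagents that add atoms: N,N-dimethylformamide, CN(C)C=O; water, O
Why: Vilsmeier–Haack formylation; the three ring positions are equivalent and strongly activated, and the new formyl group deactivates the ring against a second attack.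

Step 3
Reactants: 3 2,4,6-tris(benzyloxy)benzaldehyde
Product: 5 ring A phenol (2,4,6-tris(benzyloxy)phenol), via aryl formate 4 (not isolated)
Conditions: mCPBA, CH2Cl2, 0 → 25 °C; then K2CO3 (cat.), MeOH, 25 °C, Ar
Reagents that add atoms: 3-chloroperoxybenzoic acid, OOC(=O)c1cccc(Cl)c1
Why: Baeyer–Villiger oxidation of an electron-rich benzaldehyde; the aryl group with two ortho and one para alkoxy donors migrates in preference to hydride, and the formate is cleaved by methanolysis.

Step 4
Reactants: 6 5-bromo-2-hydroxy-3-methoxybenzaldehyde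
Product: 7 5-bromo-2,3-dihydroxybenzaldehyde
Conditions: BBr3, CH2Cl2, −78 → 0 °C; then H2O
Reagents that add atoms: none
Why: Lewis-acid cleavage of an aryl methyl ether; aryl bromide and aldehyde are inert to BBr3 at this temperature.

Step 5
Reactants: 7 5-bromo-2,3-dihydroxybenzaldehyde
Product: 8 5-bromo-2,3-bis(benzyloxy)benzaldehyde
Conditions: BnBr, K2CO3, DMF, 60 °C
Reagents that add atoms: benzyl bromide, BrCc1ccccc1
Why: Williamson ether synthesis; at 60 °C the hydrogen-bonded 2-hydroxyl is alkylated as well.

Step 6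
Reactants: 5 ring A phenol (2,4,6-tris(benzyloxy)phenol); 8 5-bromo-2,3-bis(benzyloxy)benzaldehyde
Product: 9 A–B aldehyde (2,3-bis(benzyloxy)-5-[2,4,6-tris(benzyloxy)phenoxy]benzaldehyde)
Conditions: CuI (10 mol %), picolinic acid (20 mol %), K3PO4, DMSO, 90 °C, Ar
Reagents that add atoms: none
Why: Ullmann-type copper-catalysed diaryl ether synthesis with a picolinic acid ligand, a system established for 2,6-disubstituted phenols; the bromide of 8 has no ortho substituent, so all the hindrance lies on the phenoxide, and the inert atmosphere protects that phenoxide from oxidation.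

Step 7
Reactants: 9 A–B aldehyde
Product: 11 A–B phenol (2,3-bis(benzyloxy)-5-[2,4,6-tris(benzyloxy)phenoxy]phenol), via aryl formate 10 (not isolated)
Conditions: mCPBA, CH2Cl2, 0 → 25 °C; then K2CO3 (cat.), MeOH, 25 °C
Reagents that add atoms: 3-chloroperoxybenzoic acid, OOC(=O)c1cccc(Cl)c1
Why: Baeyer–Villiger oxidation; the ortho benzyloxy group promotes aryl migration, and one equivalent of peracid at low temperature should leave the CH positions of ring A alone.

Step 8
Reactants: 12 5-bromo-1,2,3-trimethoxybenzene
Product: 13 6-bromo-2,3,4-trimethoxybenzaldehyde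
Conditions: Cl2CHOMe, TiCl4, CH2Cl2, −10 → 0 °C; then H2O
Reagents that add atoms: dichloromethyl methyl ether, COC(Cl)Cl; water, O
Why: Rieche formylation; the two free ring positions are equivalent (ortho to bromine, para to a methoxy group), so only one aldehyde can form, and any Lewis-acid demethylation next to the formyl group is harmless because step 9 removes all methyl groups.

Step 9
Reactants: 13 6-bromo-2,3,4-trimethoxybenzaldehyde
Product: 14 6-bromo-2,3,4-trihydroxybenzaldehyde
Conditions: BBr3 (4 equiv), CH2Cl2, −78 → 25 °C; then H2O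
Reagents that add atoms: none
Why: exhaustive aryl methyl ether cleavage with BBr3; bromide and aldehyde survive.

Step 10
Reactants: 14 6-bromo-2,3,4-trihydroxybenzaldehyde
Product: 15 6-bromo-2,3,4-tris(benzyloxy)benzaldehyde
Conditions: BnBr, K2CO3, DMF, 60 °C, Ar
Reagents that add atoms: benzyl bromide, BrCc1ccccc1
Why: Williamson ether synthesis under exclusion of air, as for the bromine-free 2,3,4-trihydroxybenzaldehyde.

Step 11
Reactants: 11 A–B phenol; 15 6-bromo-2,3,4-tris(benzyloxy)benzaldehyde
Product: 16 A–B–C aldehyde (2,3,4-tris(benzyloxy)-6-{2,3-bis(benzyloxy)-5-[2,4,6-tris(benzyloxy)phenoxy]phenoxy}benzaldehyde)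
Conditions: CuI (10 mol %), N,N-dimethylglycine hydrochloride (30 mol %), Cs2CO3, dioxane, 90 °C, Ar
Reagents that add atoms: none
Why: Ullmann-type diaryl ether synthesis; the ortho formyl group of 15 accelerates copper insertion into the C–Br bond, and phenol 11 has only one ortho substituent.

Step 12
Reactants: 16 A–B–C aldehyde
Product: 18 A–B–C phenol (2,3,4-tris(benzyloxy)-6-{2,3-bis(benzyloxy)-5-[2,4,6-tris(benzyloxy)phenoxy]phenoxy}phenol), via aryl formate 17 (not isolated)
Conditions: mCPBA, CH2Cl2, 0 → 25 °C; then K2CO3 (cat.), MeOH–THF, 25 °C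
Reagents that add atoms: 3-chloroperoxybenzoic acid, OOC(=O)c1cccc(Cl)c1
Why: Baeyer–Villiger oxidation; the migrating ring C carries two ortho and one para oxygen donors, the best case for aryl migration.

Step 13
Reactants: 19 4-bromo-2,6-difluorobenzaldehyde
Product: 20 4-bromo-2,6-bis(benzyloxy)benzaldehyde
Conditions: BnOH, NaH, THF, 0 → 40 °C
Reagents that add atoms: benzyl alcohol, OCc1ccccc1
Why: nucleophilic aromatic substitution; both fluorides are ortho to the formyl group and fluoride leaves far faster than the para bromide, as in the corresponding reaction with methoxide.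

Step 14
Reactants: 18 A–B–C phenol; 20 4-bromo-2,6-bis(benzyloxy)benzaldehyde
Product: 21 A–B–C–D aldehyde (2,6-bis(benzyloxy)-4-aryloxybenzaldehyde whose aryloxy group is the phenoxy residue of 18)
Conditions: CuI (20 mol %), picolinic acid (40 mol %), K3PO4, DMSO, 100 °C, Ar
Reagents that add atoms: none
Why: Ullmann-type diaryl ether synthesis under the conditions for di-ortho-substituted phenols; the bromide of 20 is unhindered and activated by the para formyl group.

Step 15
Reactants: 21 A–B–C–D aldehyde
Product: 23 A–B–C–D phenol (2,6-bis(benzyloxy)-4-aryloxyphenol whose aryloxy group is the phenoxy residue of 18), via aryl formate 22 (not isolated)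
Conditions: mCPBA, CH2Cl2, 0 → 25 °C; then K2CO3 (cat.), MeOH–THF, 25 °C, Ar
Reagents that add atoms: 3-chloroperoxybenzoic acid, OOC(=O)c1cccc(Cl)c1
Why: Baeyer–Villiger oxidation of a 2,6-dialkoxy-4-aryloxybenzaldehyde; it places the free hydroxyl of ring D between the two benzyloxy groups, where the ring E ether has to start.

Step 16
Reactants: 24 3,4,5-trihydroxybenzaldehyde
Product: 25 3,4,5-tris(benzyloxy)benzaldehyde
Conditions: BnBr, K2CO3, DMF, 60 °C, Ar
Reagents that add atoms: benzyl bromide, BrCc1ccccc1
Why: Williamson ether synthesis.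

Step 17
Reactants: 25 3,4,5-tris(benzyloxy)benzaldehyde
Product: 27 ring G phenol (3,4,5-tris(benzyloxy)phenol), via aryl formate 26 (not isolated)
Conditions: mCPBA, CH2Cl2, 25 °C; then K2CO3 (cat.), MeOH, 25 °C
Reagents that add atoms: 3-chloroperoxybenzoic acid, OOC(=O)c1cccc(Cl)c1
Why: Baeyer–Villiger oxidation; the para alkoxy group suffices for aryl migration, as with the trimethoxy analogue.

Step 18
Reactants: 28 3-bromo-4,5-dihydroxybenzaldehyde
Product: 29 3-bromo-4,5-bis(benzyloxy)benzaldehyde
Conditions: BnBr, K2CO3, DMF, 60 °C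
Reagents that add atoms: benzyl bromide, BrCc1ccccc1
Why: Williamson ether synthesis.

Step 19
Reactants: 27 ring G phenol; 29 3-bromo-4,5-bis(benzyloxy)benzaldehyde
Product: 30 F–G aldehyde (3,4-bis(benzyloxy)-5-[3,4,5-tris(benzyloxy)phenoxy]benzaldehyde)
Conditions: CuI (10 mol %), N,N-dimethylglycine hydrochloride (30 mol %), Cs2CO3, dioxane, 90 °C, Ar
Reagents that add atoms: none
Why: Ullmann-type diaryl ether synthesis between an unhindered phenol and a 5-bromovanillin-type bromide, the classical substrate pair for this reaction.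

Step 20
Reactants: 30 F–G aldehyde
Product: 32 F–G phenol (3,4-bis(benzyloxy)-5-[3,4,5-tris(benzyloxy)phenoxy]phenol), via aryl formate 31 (not isolated)
Conditions: mCPBA, CH2Cl2, 25 °C; then K2CO3 (cat.), MeOH, 25 °C
Reagents that add atoms: 3-chloroperoxybenzoic acid, OOC(=O)c1cccc(Cl)c1
Why: Baeyer–Villiger oxidation with a para benzyloxy donor on the migrating ring; the hydroxyl appears on the ring F carbon meant for ring E.

Step 21
Reactants: 33 2,3-dihydroxybenzaldehyde
Product: 34 3-(benzyloxy)-2-hydroxybenzaldehyde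
Conditions: NaH (2.1 equiv), DMSO–THF, 25 °C; then BnBr (1.0 equiv)
Reagents that add atoms: benzyl bromide, BrCc1ccccc1
Why: Williamson alkylation of the dianion; the 3-phenoxide is the more nucleophilic site because the 2-phenoxide is conjugated with and chelated to the formyl group.

Step 22
Reactants: 34 3-(benzyloxy)-2-hydroxybenzaldehyde
Product: 35 3-(benzyloxy)benzene-1,2-diol
Conditions: H2O2 (30 %), NaOH, H2O–THF, 0 → 25 °C; then HCl
Reagents that add atoms: hydrogen peroxide, OO
Why: Dakin oxidation of an ortho-hydroxybenzaldehyde, the standard way from ortho-vanillin-type aldehydes to 3-alkoxycatechols.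

Step 23
Reactants: 35 3-(benzyloxy)benzene-1,2-diol
Product: 36 3-(benzyloxy)-4,5,6-tribromobenzene-1,2-diol
Conditions: Br2 (3.1 equiv), NaOAc, AcOH–CH2Cl2, 0 → 25 °C
Reagents that add atoms: bromine, BrBr
Why: electrophilic aromatic bromination; each of the three free positions is ortho or para to an oxygen, and acetate takes up the hydrogen bromide that would otherwise attack the benzyl ether.

Step 24
Reactants: 36 3-(benzyloxy)-4,5,6-tribromobenzene-1,2-diol
Product: 37 3-(benzyloxy)-4,5,6-tribromocyclohexa-3,5-diene-1,2-dione (3-benzyloxy-4,5,6-tribromo-ortho-benzoquinone)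
Conditions: PhI(OAc)2, CH2Cl2, 0 °C
Reagents that add atoms: none
Why: two-electron oxidation of a catechol to the ortho-quinone by a hypervalent iodine reagent in a non-nucleophilic solvent; the fully substituted quinone cannot dimerise by cycloaddition.

Step 25
Reactants: 37 3-benzyloxy-4,5,6-tribromo-ortho-benzoquinone; 23 A–B–C–D phenol; 32 F–G phenol
Product: 39 protected heptamer quinone (3-(benzyloxy)-6-bromo-5-(phenoxy residue of 23)-4-(phenoxy residue of 32)cyclohexa-3,5-diene-1,2-dione), via monoaryloxy dibromoquinone 38 (not isolated)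
Conditions: Cs2CO3, 4 Å MS, MeCN–THF, −40 °C, slow addition of 23 to 37 (1.1 equiv); then 32 (1.3 equiv), Cs2CO3, −40 → 0 °C
Reagents that add atoms: none
Why: Each phenoxide adds in conjugate fashion to a bromine-bearing β-carbon of the ortho-quinone and the resulting enolate expels bromide, restoring the quinone; the closest known reaction type is the replacement of the 4- and 5-halides of tetrahalo-ortho-benzoquinones by phenoxides and the oxa-Michael addition/elimination of phenols on bromo-ortho-quinones. No ring is closed and no stereocentre is formed; two C–O bonds of ring E are made. The selectivity required is site order: the phenoxide of 23 must take C5 and leave C4 for that of 32. C5 is the β-carbon of the enone whose α-carbon C6 bears the inductively withdrawing bromine, whereas C4 is the β-carbon of the benzyl enol ether at C3 and is made electron-rich by lone-pair donation, so the first equivalent should enter at C5 and give 38. In 38 the aryloxy group turns C5 into a vinylogous carbonate carbon with a poorer leaving group than bromide, which should send the second, unhindered phenoxide to C4 and not into exchange at C5. Slow addition of 23 to a slight excess of 37 at low temperature guards against double substitution by the tetramer, and a carbonate base keeps the phenoxide concentration low, which should limit electron transfer to the quinone and favour O- over C-attack; ring D has no free ortho or para position for C-attack. The α-bromine at C6 is not on a conjugate position of its own carbonyl and stays in place.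

Step 26
Reactants: 39 protected heptamer quinone
Product: 40 protected heptamer bromocatechol (3-(benzyloxy)-6-bromo-5-(phenoxy residue of 23)-4-(phenoxy residue of 32)benzene-1,2-diol)
Conditions: Na2S2O4, THF–H2O, 25 °C
Reagents that add atoms: none
Why: dithionite reduction of a quinone to the catechol under neutral aqueous conditions; ring E becomes aromatic, and benzyl ethers and the aryl bromide are untouched.

Step 27
Reactants: 40 protected heptamer bromocatechol
Product: 41 CNP0137585.0 (40 with all sixteen benzyl groups and the ring E bromine replaced by hydrogen)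
Conditions: H2 (1 atm), Pd(OH)2/C, NaOAc, THF–MeOH, 25 °C; work-up under Ar
Reagents that add atoms: none
Why: palladium-catalysed hydrogenolysis of benzyl aryl ethers and of the aryl C–Br bond in one operation; acetate takes up the hydrogen bromide, and diaryl ethers are inert under these conditions.

## Compound list

1 | phloroglucinol (benzene-1,3,5-triol) | Oc1cc(O)cc(O)c1 | starting material
2 | 1,3,5-tris(benzyloxy)benzene | c9ccccc9COc1cc(OCc9ccccc9)cc(OCc9ccccc9)c1 | intermediate
3 | 2,4,6-tris(benzyloxy)benzaldehyde | O=Cc1c(OCc9ccccc9)cc(OCc9ccccc9)cc1OCc9ccccc9 | intermediate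
4 | 2,4,6-tris(benzyloxy)phenyl formate (not isolated) | O=COc1c(OCc9ccccc9)cc(OCc9ccccc9)cc1OCc9ccccc9 | intermediate
5 | ring A phenol, 2,4,6-tris(benzyloxy)phenol | Oc1c(OCc9ccccc9)cc(OCc9ccccc9)cc1OCc9ccccc9 | intermediate
6 | 5-bromo-2-hydroxy-3-methoxybenzaldehyde | COc1cc(Br)cc(C=O)c1O | starting material
7 | 5-bromo-2,3-dihydroxybenzaldehyde | O=Cc1cc(Br)cc(O)c1O | intermediate
8 | 5-bromo-2,3-bis(benzyloxy)benzaldehyde | O=Cc1cc(Br)cc(OCc9ccccc9)c1OCc9ccccc9 | intermediate
9 | A–B aldehyde, 2,3-bis(benzyloxy)-5-[2,4,6-tris(benzyloxy)phenoxy]benzaldehyde | c9ccccc9COc1cc(OCc9ccccc9)c(Oc2cc(OCc9ccccc9)c(OCc9ccccc9)c(C=O)c2)c(OCc9ccccc9)c1 | intermediate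
10 | A–B aryl formate, 2,3-bis(benzyloxy)-5-[2,4,6-tris(benzyloxy)phenoxy]phenyl formate (not isolated) | c9ccccc9COc1cc(OCc9ccccc9)c(Oc2cc(OCc9ccccc9)c(OCc9ccccc9)c(OC=O)c2)c(OCc9ccccc9)c1 | intermediate
11 | A–B phenol, 2,3-bis(benzyloxy)-5-[2,4,6-tris(benzyloxy)phenoxy]phenol | c9ccccc9COc1cc(OCc9ccccc9)c(Oc2cc(OCc9ccccc9)c(OCc9ccccc9)c(O)c2)c(OCc9ccccc9)c1 | intermediate
12 | 5-bromo-1,2,3-trimethoxybenzene | COc1cc(Br)cc(OC)c1OC | starting material
13 | 6-bromo-2,3,4-trimethoxybenzaldehyde | O=Cc1c(Br)cc(OC)c(OC)c1OC | intermediate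
14 | 6-bromo-2,3,4-trihydroxybenzaldehyde | O=Cc1c(Br)cc(O)c(O)c1O | intermediate
15 | 6-bromo-2,3,4-tris(benzyloxy)benzaldehyde | O=Cc1c(Br)cc(OCc9ccccc9)c(OCc9ccccc9)c1OCc9ccccc9 | intermediate
16 | A–B–C aldehyde, 2,3,4-tris(benzyloxy)-6-{2,3-bis(benzyloxy)-5-[2,4,6-tris(benzyloxy)phenoxy]phenoxy}benzaldehyde | c9ccccc9COc1cc(OCc9ccccc9)c(Oc2cc(OCc9ccccc9)c(OCc9ccccc9)c(Oc3cc(OCc9ccccc9)c(OCc9ccccc9)c(OCc9ccccc9)c3C=O)c2)c(OCc9ccccc9)c1 | intermediate
17 | A–B–C aryl formate, formate ester of 18 (not isolated) | c9ccccc9COc1cc(OCc9ccccc9)c(Oc2cc(OCc9ccccc9)c(OCc9ccccc9)c(Oc3cc(OCc9ccccc9)c(OCc9ccccc9)c(OCc9ccccc9)c3OC=O)c2)c(OCc9ccccc9)c1 | intermediate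
18 | A–B–C phenol, 2,3,4-tris(benzyloxy)-6-{2,3-bis(benzyloxy)-5-[2,4,6-tris(benzyloxy)phenoxy]phenoxy}phenol | c9ccccc9COc1cc(OCc9ccccc9)c(Oc2cc(OCc9ccccc9)c(OCc9ccccc9)c(Oc3cc(OCc9ccccc9)c(OCc9ccccc9)c(OCc9ccccc9)c3O)c2)c(OCc9ccccc9)c1 | intermediate
19 | 4-bromo-2,6-difluorobenzaldehyde | O=Cc1c(F)cc(Br)cc1F | starting material
20 | 4-bromo-2,6-bis(benzyloxy)benzaldehyde | O=Cc1c(OCc9ccccc9)cc(Br)cc1OCc9ccccc9 | intermediate
21 | A–B–C–D aldehyde, 2,6-bis(benzyloxy)-4-aryloxybenzaldehyde with the phenoxy residue of 18 as aryloxy group | c9ccccc9COc1cc(OCc9ccccc9)c(Oc2cc(OCc9ccccc9)c(OCc9ccccc9)c(Oc3cc(OCc9ccccc9)c(OCc9ccccc9)c(OCc9ccccc9)c3Oc4cc(OCc9ccccc9)c(C=O)c(OCc9ccccc9)c4)c2)c(OCc9ccccc9)c1 | intermediate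
22 | A–B–C–D aryl formate, formate ester of 23 (not isolated) | c9ccccc9COc1cc(OCc9ccccc9)c(Oc2cc(OCc9ccccc9)c(OCc9ccccc9)c(Oc3cc(OCc9ccccc9)c(OCc9ccccc9)c(OCc9ccccc9)c3Oc4cc(OCc9ccccc9)c(OC=O)c(OCc9ccccc9)c4)c2)c(OCc9ccccc9)c1 | intermediate
23 | A–B–C–D phenol, 2,6-bis(benzyloxy)-4-aryloxyphenol with the phenoxy residue of 18 as aryloxy group | c9ccccc9COc1cc(OCc9ccccc9)c(Oc2cc(OCc9ccccc9)c(OCc9ccccc9)c(Oc3cc(OCc9ccccc9)c(OCc9ccccc9)c(OCc9ccccc9)c3Oc4cc(OCc9ccccc9)c(O)c(OCc9ccccc9)c4)c2)c(OCc9ccccc9)c1 | intermediate
24 | 3,4,5-trihydroxybenzaldehyde | O=Cc1cc(O)c(O)c(O)c1 | starting material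
25 | 3,4,5-tris(benzyloxy)benzaldehyde | O=Cc1cc(OCc9ccccc9)c(OCc9ccccc9)c(OCc9ccccc9)c1 | intermediate
26 | 3,4,5-tris(benzyloxy)phenyl formate (not isolated) | O=COc1cc(OCc9ccccc9)c(OCc9ccccc9)c(OCc9ccccc9)c1 | intermediate
27 | ring G phenol, 3,4,5-tris(benzyloxy)phenol | Oc1cc(OCc9ccccc9)c(OCc9ccccc9)c(OCc9ccccc9)c1 | intermediate
28 | 3-bromo-4,5-dihydroxybenzaldehyde | O=Cc1cc(O)c(O)c(Br)c1 | starting material
29 | 3-bromo-4,5-bis(benzyloxy)benzaldehyde | O=Cc1cc(OCc9ccccc9)c(OCc9ccccc9)c(Br)c1 | intermediate
30 | F–G aldehyde, 3,4-bis(benzyloxy)-5-[3,4,5-tris(benzyloxy)phenoxy]benzaldehyde | O=Cc1cc(OCc9ccccc9)c(OCc9ccccc9)c(Oc2cc(OCc9ccccc9)c(OCc9ccccc9)c(OCc9ccccc9)c2)c1 | intermediate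
31 | F–G aryl formate, 3,4-bis(benzyloxy)-5-[3,4,5-tris(benzyloxy)phenoxy]phenyl formate (not isolated) | O=COc1cc(OCc9ccccc9)c(OCc9ccccc9)c(Oc2cc(OCc9ccccc9)c(OCc9ccccc9)c(OCc9ccccc9)c2)c1 | intermediate
32 | F–G phenol, 3,4-bis(benzyloxy)-5-[3,4,5-tris(benzyloxy)phenoxy]phenol | Oc1cc(OCc9ccccc9)c(OCc9ccccc9)c(Oc2cc(OCc9ccccc9)c(OCc9ccccc9)c(OCc9ccccc9)c2)c1 | intermediate
33 | 2,3-dihydroxybenzaldehyde | O=Cc1cccc(O)c1O | starting material
34 | 3-(benzyloxy)-2-hydroxybenzaldehyde | O=Cc1cccc(OCc9ccccc9)c1O | intermediate
35 | 3-(benzyloxy)benzene-1,2-diol | Oc1cccc(OCc9ccccc9)c1O | intermediate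
36 | 3-(benzyloxy)-4,5,6-tribromobenzene-1,2-diol | Oc1c(O)c(OCc9ccccc9)c(Br)c(Br)c1Br | intermediate
37 | 3-(benzyloxy)-4,5,6-tribromocyclohexa-3,5-diene-1,2-dione | O=C1C(=O)C(OCc9ccccc9)=C(Br)C(Br)=C1Br | intermediate
38 | 3-(benzyloxy)-4,6-dibromo-5-aryloxycyclohexa-3,5-diene-1,2-dione with the phenoxy residue of 23 as aryloxy group (not isolated) | c9ccccc9COc1cc(OCc9ccccc9)c(Oc2cc(OCc9ccccc9)c(OCc9ccccc9)c(Oc3cc(OCc9ccccc9)c(OCc9ccccc9)c(OCc9ccccc9)c3Oc4cc(OCc9ccccc9)c(OC5=C(Br)C(=O)C(=O)C(OCc9ccccc9)=C5Br)c(OCc9ccccc9)c4)c2)c(OCc9ccccc9)c1 | intermediate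
39 | protected heptamer quinone, 3-(benzyloxy)-6-bromo-5-(phenoxy residue of 23)-4-(phenoxy residue of 32)cyclohexa-3,5-diene-1,2-dione | c9ccccc9COc1cc(OCc9ccccc9)c(Oc2cc(OCc9ccccc9)c(OCc9ccccc9)c(Oc3cc(OCc9ccccc9)c(OCc9ccccc9)c(OCc9ccccc9)c3Oc4cc(OCc9ccccc9)c(OC5=C(Br)C(=O)C(=O)C(OCc9ccccc9)=C5Oc6cc(OCc9ccccc9)c(OCc9ccccc9)c(Oc7cc(OCc9ccccc9)c(OCc9ccccc9)c(OCc9ccccc9)c7)c6)c(OCc9ccccc9)c4)c2)c(OCc9ccccc9)c1 | intermediate
40 | protected heptamer bromocatechol, 3-(benzyloxy)-6-bromo-5-(phenoxy residue of 23)-4-(phenoxy residue of 32)benzene-1,2-diol | c9ccccc9COc1cc(OCc9ccccc9)c(Oc2cc(OCc9ccccc9)c(OCc9ccccc9)c(Oc3cc(OCc9ccccc9)c(OCc9ccccc9)c(OCc9ccccc9)c3Oc4cc(OCc9ccccc9)c(Oc5c(Br)c(O)c(O)c(OCc9ccccc9)c5Oc6cc(OCc9ccccc9)c(OCc9ccccc9)c(Oc7cc(OCc9ccccc9)c(OCc9ccccc9)c(OCc9ccccc9)c7)c6)c(OCc9ccccc9)c4)c2)c(OCc9ccccc9)c1 | intermediate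
41 | CNP0137585.0, the free heptamer (rings A to G, eighteen hydroxyls) | Oc1cc(O)c(Oc2cc(O)c(O)c(Oc3cc(O)c(O)c(O)c3Oc3cc(O)c(Oc4cc(O)c(O)c(O)c4Oc4cc(O)c(O)c(Oc5cc(O)c(O)c(O)c5)c4)c(O)c3)c2)c(O)c1 | target

## Step count and uncertain steps

Total step count: 27. Longest linear sequence: 12 steps (1, 2, 3, 6, 7, 11, 12, 14, 15, 25, 26, 27).

**Step 25 (key step).** Three processes are most likely to go wrong.
- Electron transfer from the very electron-rich ring D phenoxide to the strongly oxidising quinone could lead to phenoxyl-radical chemistry instead of substitution.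
- Site order could be lost, through first attack at C4 or through displacement of the first aryloxy group by the second phenoxide, since the difference between the two β-carbons rests on a substituent effect alone.
- The ambident F–G phenoxide could attack through carbon.

Within the approach, the order of phenol addition can be inverted if C4 proves the more reactive site. The fallback gives up the quinone and continues the coupling–oxidation cycle of the tetramer. It sets out from 23:
- Copper-catalysed coupling with 15 (conditions of step 14) should give pentamer aldehyde F1, and Baeyer–Villiger oxidation with methanolysis (as in step 15) pentamer phenol F2.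
- Coupling of F2 with 8 should give hexamer aldehyde F3, and oxidation hexamer phenol F4.
- Coupling of F4 with 20 should give heptamer aldehyde F5, and oxidation heptamer phenol F6, which carries seventeen benzyl ethers and a free hydroxyl at C4 of ring G.
- Hydrogenolysis of F6 as in step 27 comes back to the route at 41.

**Step 14.** The phenoxide oxygen of 18 is shielded by an aryloxy and a benzyloxy group. Ligand exchange at copper may therefore be slow, and reduction of the bromide or oxidation of the phenoxide may overtake the coupling. The fallback changes the ring D partner from electrophile to nucleophile. From 20, palladium-catalysed borylation with B2(OH)4 (Pd(OAc)2, XPhos, KOAc, EtOH, 80 °C) should give [3,5-bis(benzyloxy)-4-formylphenyl]boronic acid F7. F7 is joined to 18 by Chan–Lam coupling (Cu(OAc)2, pyridine, 4 Å MS, CH2Cl2, air, 25 °C), an oxidative coupling at room temperature that accepts phenols with two ortho substituents. It comes back to the route at 21.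

**Step 6.** The same steric shielding applies to 5, and its phenoxide is in addition the most easily oxidised in the route, so oxidative degradation under copper catalysis is the likely failure. The fallback sets out from 5 and 8 and uses palladium-catalysed C–O cross-coupling (Pd(OAc)2, tBuXPhos, K3PO4, toluene, 100 °C). Here the ether bond forms by reductive elimination from an arylpalladium phenoxide held by a bulky biarylphosphine, and no copper phenoxide is involved. It comes back to the route at 9 and makes no new compound.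

**Step 27.** Sixteen hydrogenolyses and one hydrodebromination must all go to completion on one molecule. Bromide and the increasingly polar, strongly adsorbing polyphenol may slow the catalyst and leave partially benzylated material, and the product may oxidise during a long reaction or work-up. The fallback separates the two tasks. From 40, BCl3 with pentamethylbenzene (CH2Cl2, −78 °C) should remove all benzyl groups by Lewis-acid cleavage and give the ring E bromo heptaphenol F8. A short hydrodebromination of F8 (H2, Pd/C, NaOAc, MeOH) comes back to the route at 41.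

## Further compounds

F1 | step 25 | pentamer aldehyde, 23 O-arylated on its ring D hydroxyl with a 2-formyl-3,4,5-tris(benzyloxy)phenyl group | c9ccccc9COc1cc(OCc9ccccc9)c(Oc2cc(OCc9ccccc9)c(OCc9ccccc9)c(Oc3cc(OCc9ccccc9)c(OCc9ccccc9)c(OCc9ccccc9)c3Oc4cc(OCc9ccccc9)c(Oc5cc(OCc9ccccc9)c(OCc9ccccc9)c(OCc9ccccc9)c5C=O)c(OCc9ccccc9)c4)c2)c(OCc9ccccc9)c1
F2 | step 25 | pentamer phenol, F1 with hydroxyl in place of the formyl group | c9ccccc9COc1cc(OCc9ccccc9)c(Oc2cc(OCc9ccccc9)c(OCc9ccccc9)c(Oc3cc(OCc9ccccc9)c(OCc9ccccc9)c(OCc9ccccc9)c3Oc4cc(OCc9ccccc9)c(Oc5cc(OCc9ccccc9)c(OCc9ccccc9)c(OCc9ccccc9)c5O)c(OCc9ccccc9)c4)c2)c(OCc9ccccc9)c1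
F3 | step 25 | hexamer aldehyde, F2 O-arylated on its ring E hydroxyl with a 3,4-bis(benzyloxy)-5-formylphenyl group | c9ccccc9COc1cc(OCc9ccccc9)c(Oc2cc(OCc9ccccc9)c(OCc9ccccc9)c(Oc3cc(OCc9ccccc9)c(OCc9ccccc9)c(OCc9ccccc9)c3Oc4cc(OCc9ccccc9)c(Oc5cc(OCc9ccccc9)c(OCc9ccccc9)c(OCc9ccccc9)c5Oc6cc(OCc9ccccc9)c(OCc9ccccc9)c(C=O)c6)c(OCc9ccccc9)c4)c2)c(OCc9ccccc9)c1
F4 | step 25 | hexamer phenol, F3 with hydroxyl in place of the formyl group | c9ccccc9COc1cc(OCc9ccccc9)c(Oc2cc(OCc9ccccc9)c(OCc9ccccc9)c(Oc3cc(OCc9ccccc9)c(OCc9ccccc9)c(OCc9ccccc9)c3Oc4cc(OCc9ccccc9)c(Oc5cc(OCc9ccccc9)c(OCc9ccccc9)c(OCc9ccccc9)c5Oc6cc(OCc9ccccc9)c(OCc9ccccc9)c(O)c6)c(OCc9ccccc9)c4)c2)c(OCc9ccccc9)c1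
F5 | step 25 | heptamer aldehyde, F4 O-arylated on its ring F hydroxyl with a 3,5-bis(benzyloxy)-4-formylphenyl group | c9ccccc9COc1cc(OCc9ccccc9)c(Oc2cc(OCc9ccccc9)c(OCc9ccccc9)c(Oc3cc(OCc9ccccc9)c(OCc9ccccc9)c(OCc9ccccc9)c3Oc4cc(OCc9ccccc9)c(Oc5cc(OCc9ccccc9)c(OCc9ccccc9)c(OCc9ccccc9)c5Oc6cc(OCc9ccccc9)c(OCc9ccccc9)c(Oc7cc(OCc9ccccc9)c(C=O)c(OCc9ccccc9)c7)c6)c(OCc9ccccc9)c4)c2)c(OCc9ccccc9)c1
F6 | step 25 | heptamer phenol, F5 with hydroxyl in place of the formyl group (seventeen benzyl ethers, free hydroxyl at C4 of ring G) | c9ccccc9COc1cc(OCc9ccccc9)c(Oc2cc(OCc9ccccc9)c(OCc9ccccc9)c(Oc3cc(OCc9ccccc9)c(OCc9ccccc9)c(OCc9ccccc9)c3Oc4cc(OCc9ccccc9)c(Oc5cc(OCc9ccccc9)c(OCc9ccccc9)c(OCc9ccccc9)c5Oc6cc(OCc9ccccc9)c(OCc9ccccc9)c(Oc7cc(OCc9ccccc9)c(O)c(OCc9ccccc9)c7)c6)c(OCc9ccccc9)c4)c2)c(OCc9ccccc9)c1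
F7 | step 14 | [3,5-bis(benzyloxy)-4-formylphenyl]boronic acid | O=Cc1c(OCc9ccccc9)cc(B(O)O)cc1OCc9ccccc9
F0 | step 6 | none | none
F8 | step 27 | ring E bromo heptaphenol, 41 with bromine at C2 of ring E | Oc1cc(O)c(Oc2cc(O)c(O)c(Oc3cc(O)c(O)c(O)c3Oc4cc(O)c(Oc5c(Br)c(O)c(O)c(O)c5Oc6cc(O)c(O)c(Oc7cc(O)c(O)c(O)c7)c6)c(O)c4)c2)c(O)c1
A1 | alternative 1 | methyl 4-[3-(allyloxy)-4,5-bis(benzyloxy)phenoxy]-3,5-dioxohexanoate (racemic) | COC(=O)CC(=O)C(Oc1cc(OCC=C)c(OCc9ccccc9)c(OCc9ccccc9)c1)C(C)=O
A2 | alternative 1 | 2-[3-(allyloxy)-4,5-bis(benzyloxy)phenoxy]benzene-1,3,5-triol | Oc1cc(O)c(Oc2cc(OCC=C)c(OCc9ccccc9)c(OCc9ccccc9)c2)c(O)c1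
A3 | alternative 2 | dimethyl 3-aryloxypent-2-enedioate with the phenoxy residue of 18 as aryloxy group | c9ccccc9COc1cc(OCc9ccccc9)c(Oc2cc(OCc9ccccc9)c(OCc9ccccc9)c(Oc3cc(OCc9ccccc9)c(OCc9ccccc9)c(OCc9ccccc9)c3OC(CC(=O)OC)=CC(=O)OC)c2)c(OCc9ccccc9)c1
A4 | alternative 2 | dimethyl 2-{3,4,5-tris(benzyloxy)-2-[3,4-bis(benzyloxy)-5-(3,4,5-tris(benzyloxy)phenoxy)phenoxy]phenoxy}propanedioate | COC(=O)C(Oc1cc(OCc9ccccc9)c(OCc9ccccc9)c(OCc9ccccc9)c1Oc2cc(OCc9ccccc9)c(OCc9ccccc9)c(Oc3cc(OCc9ccccc9)c(OCc9ccccc9)c(OCc9ccccc9)c3)c2)C(=O)OC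
A5 | alternative 2 | protected heptamer with ring D as dimethyl 4,6-dihydroxy-2-(A–B–C aryloxy)-5-(E–F–G aryloxy)benzene-1,3-dicarboxylate | c9ccccc9COc1cc(OCc9ccccc9)c(Oc2cc(OCc9ccccc9)c(OCc9ccccc9)c(Oc3cc(OCc9ccccc9)c(OCc9ccccc9)c(OCc9ccccc9)c3Oc3c(C(=O)OC)c(O)c(Oc4cc(OCc9ccccc9)c(OCc9ccccc9)c(OCc9ccccc9)c4Oc4cc(OCc9ccccc9)c(OCc9ccccc9)c(Oc5cc(OCc9ccccc9)c(OCc9ccccc9)c(OCc9ccccc9)c5)c4)c(O)c3C(=O)OC)c2)c(OCc9ccccc9)c1
A6 | alternative 3 | 3,4-bis(benzyloxy)cyclobut-2-en-1-one (racemic) | O=C1C=C(OCc9ccccc9)C1OCc9ccccc9
A7 | alternative 3 | 1,3,5-tris(benzyloxy)-2-(ethynyloxy)benzene | C#COc1c(OCc9ccccc9)cc(OCc9ccccc9)cc1OCc9ccccc9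
A8 | alternative 3 | A–B phenol, 2,3-bis(benzyloxy)-5-[2,4,6-tris(benzyloxy)phenoxy]phenol (identical with 11) | Oc1cc(Oc2c(OCc9ccccc9)cc(OCc9ccccc9)cc2OCc9ccccc9)cc(OCc9ccccc9)c1OCc9ccccc9
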